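The earlier runs and the new flask were computed for an exercise, noise included.

You cannot count more chains than there were beginnings, so a flask's average chain length, the number-average degree of polymerisation, has a floor that you can reckon before the flask is run, provided initiator does the beginning. The chain ceiling, the initiator charged with each unit counted as one possible beginning, is 7.40 mM in the flask.

all flasks: initiator 7.4 mol%
- Thursday's: free monomer 0.10 M; transfer agent 1.5 mM; run made earlier
- Tuesday's: free monomer 0.10 M; transfer agent 2.2 mM; run made earlier
- Wednesday's: free monomer 0.050 M; transfer agent 3 mM; run made earlier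
- flask: free monomer 0.10 M; transfer agent 3.00 mM; time 4.0 h

| run | time / h | monomer in chains / % | free monomer / % |
|---|---|---|---|
| Thursday's | 0.500 | 11 | 92 |
| Thursday's | 1.00 | 18 | 82 |
| Thursday's | 1.50 | 25 | 76 |
| Thursday's | 2.50 | 36 | 62 |
| Thursday's | 3.00 | 42 | 58 |
| Thursday's | 4.00 | 52 | 50 |
| Tuesday's | 0.500 | 9 | 92 |
| Tuesday's | 1.00 | 19 | 83 |
| Tuesday's | 1.50 | 24 | 74 |
| Tuesday's | 2.50 | 35 | 60 |
| Tuesday's | 3.00 | 40 | 59 |
| Tuesday's | 4.00 | 51 | 49 |
| Wednesday's | 0.333 | 3 | 97 |
| Wednesday's | 1.00 | 8 | 90 |
| Wednesday's | 2.00 | 17 | 82 |
| Wednesday's | 3.00 | 22 | 78 |
| Wednesday's | 4.00 | 28 | 72 |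

(standard deviation of a reading: 1.5 percentage points)

- the average divides the monomer in chains by the number of chains begun, living and dead together
- what was read earlier has a scatter of 1.5 percentage points, one standard deviation
- the earlier runs do not show the number of chains; that part of a forecast is a guess

- average number of monomer units in a chain (chains begun, living or dead) at 4.0 h
- part of the free monomer that has reacted at 4.0 h

1. Take the main step first: free monomer adds to living ends begun by initiator, pseudo-first-order while their number holds. Thursday's and Tuesday's runs leave on average 49.5% of it at 4.0 h, a reading of 0.176 h⁻¹. Wednesday's run reads 0.0821 h⁻¹, about half of that, with half the initiator, although it held 3 mM of transfer agent against Thursday's 1.5 mM. So you can expect 50.5% reacted in the flask, and with every unit of initiator beginning a chain, the average is 50.5 mM over the ceiling, 6.82.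

2. Now add loss: initiator that decays without beginning a chain lowers the count and lifts the average above 6.82. The runs do not show chains, so this size is a guess, and I hold it small.

3. Last, add the transfer agent: if it stops a living end, the dead chain stays in the count, which takes living and dead together, so the count stays put, but a dead end adds no more monomer, which lowers the monomer in chains and the average with it. The second and third steps pull opposite ways and I hold both small, so my reckoning stays near 6.82.

The forecast differs on the count of chains, giving 12.5 and 49% with “Chains are 3 mM from the agent plus a guessed 1 mM from initiator”.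

The flask gives 7.61 units per chain and 49.1% reacted.

    living end + transfer agent → dead chain (kL = 27.1 M⁻¹ h⁻¹)
    free monomer + living end → monomer in chains + living end, rate k2*[living end]*[free monomer] (k = 28.8 M⁻¹ h⁻¹)
    free monomer + initiator → living end + monomer in chains (k = 30.1 M⁻¹ h⁻¹)
    initiator → spent initiator (k = 0.415 h⁻¹)

At 4.00 h the flask holds 5.15 mM of living ends, 1.31 mM of dead chains and 0.948 mM of spent initiator, which add up to 7.41 mM, the ceiling of 7.40 mM. Now use the ceiling on the neighbouring flask with 0.0075 M of transfer agent, where 43.8% has reacted. Its ceiling is the same 7.40 mM, and taking off its 0.947 mM of spent initiator leaves 6.45 mM of chains. Its monomer in chains over that count is 6.78, and that neighbouring flask's simulated average is 6.78.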